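**Retrosynthetic overview**

1. Gentiside K is the tetracosyl ester of 2,3-dihydroxybenzoic acid: one benzene ring (bought intact, no ring is formed), an unbranched saturated C24 chain, no stereocentre.
2. Key disconnection: the C2–C3 bond of the alkyl chain, made by anodic decarboxylative radical heterocoupling (mixed Kolbe electrolysis) of tricosanoic acid (gives the docosyl radical) with 3-[(2,3-diacetoxybenzoyl)oxy]propanoic acid (gives the 2-aroyloxyethyl radical). Two carboxyl-bearing carbons of like polarity are joined, and both CO2H groups act as traceless activators.
3. Enabling feature: C2 and C3 are both unsubstituted primary sp3 CH2 carbons of an unfunctionalised chain. C2 is β to the ester oxygen, where a radical is neither stabilised nor fragile (its 1,2-acyloxy shift is degenerate). The benzene ring carries its two phenol oxygens (ring C2 and C3) as acetates beside the ester carbonyl, so it is too electron-poor to be oxidised at the anode.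
4. The coupling acid comes from 2,3-dihydroxybenzoic acid in three steps (O-acetylation, acylation of tert-butyl 3-hydroxypropanoate, tert-butyl cleavage); after the coupling only acetate removal remains.

Key step: step 4

Remark on the chemistry: the target has no stereocentre and no stereogenic double bond; it is achiral, so the route needs no stereocontrol.

**Step 1**
Reactants: 1 2,3-dihydroxybenzoic acid
Product: 2 2,3-diacetoxybenzoic acid
Conditions: Ac2O (4 equiv), conc. H2SO4 (cat.), 60 °C; then H2O, 0 °C → rt, filter
Reagents that add atoms: acetic anhydride, CC(=O)OC(C)=O
Why: Acid-catalysed O-acetylation of both phenols (the aspirin-type reaction) should proceed cleanly, and the aqueous quench hydrolyses any mixed carboxylic anhydride back to the free acid.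

**Step 2**
Reactants: 2 2,3-diacetoxybenzoic acid; 3 tert-butyl 3-hydroxypropanoate
Product: 5 tert-butyl 3-[(2,3-diacetoxybenzoyl)oxy]propanoate, via 2,3-diacetoxybenzoyl chloride 4 (not isolated)
Conditions: (COCl)2 (1.2 equiv), DMF (cat.), CH2Cl2, 0 °C → rt, evaporate; then 3 (1.1 equiv), pyridine (2 equiv), CH2Cl2, 0 °C → rt
Reagents that add atoms: oxalyl chloride, O=C(Cl)C(=O)Cl (supplies the chlorine of 4; no reagent atom remains in 5)
Why: Acid chloride formation via Vilsmeier-type activation followed by pyridine-mediated O-acylation of a primary alcohol is standard, and pyridine without DMAP is too weak a base and acyl-transfer catalyst to cause E1cB loss of the aroyloxy group or acetyl scrambling.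

**Step 3**
Reactants: 5 tert-butyl 3-[(2,3-diacetoxybenzoyl)oxy]propanoate
Product: 6 3-[(2,3-diacetoxybenzoyl)oxy]propanoic acid
Conditions: TFA/CH2Cl2 (1:3), rt; evaporate, co-evaporate with toluene
Reagents that add atoms: none
Why: Acidolysis of the tert-butyl ester (AAL1, loss of isobutene) should leave the aryl acetates and the benzoate linkage untouched, since they are stable to anhydrous TFA.

**Step 4**
Reactants: 6 3-[(2,3-diacetoxybenzoyl)oxy]propanoic acid (4 equiv, added in two portions); 7 tricosanoic acid (1 equiv, ca. 0.03 M)
Product: 8 tetracosyl 2,3-diacetoxybenzoate
Conditions: KOH (10 mol% of total CO2H, pre-mixed with the acids), acetone, 45 °C, undivided cell, Pt|Pt, constant current at high current density with rapid polarity alternation (50 ms), ca. 2.5 F per mol of total acid; silica chromatography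
Reagents that add atoms: none
Why: Both carboxylates are discharged at the anode and lose CO2 (Kolbe electrolysis), which gives the docosyl radical and the 2-(2,3-diacetoxybenzoyloxy)ethyl radical side by side in the radical-rich layer at the electrode, where they combine to form the C2–C3 bond of the chain. The closest known reaction type is the mixed (crossed) Kolbe coupling of a fatty acid with a functionalised co-acid, which is established for long-chain acids and for β-acyloxy acids. No ring is closed and no stereocentre is formed, so only chemoselectivity has to be secured. Cross- over homo-coupling is secured statistically by the fourfold excess of the cheap and more acidic acid 6 (discharged preferentially, therefore dosed in portions), and the two homodimers (a C44 alkane and a butane-1,4-diyl diester) differ strongly in polarity from 8. Radical coupling should win over further oxidation to a cation because both radicals are primary and unstabilised, the 1,2-acyloxy shift of the β-acyloxyethyl radical is degenerate, and the diacetylated, ester-substituted benzene ring is too electron-poor to be oxidised at the working potential. Alcohol-free acetone and the buffering excess of acid should keep the aryl acetates intact, and polarity alternation strips the waxy hydrocarbon film from the electrodes.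

**Step 5**
Reactants: 8 tetracosyl 2,3-diacetoxybenzoate
Product: 9 Gentiside K (tetracosyl 2,3-dihydroxybenzoate)
Conditions: HCl (1.25 M in MeOH)/CH2Cl2 (1:1), rt → 40 °C, under Ar
Reagents that add atoms: none
Why: Acid-catalysed transesterification with methanol should remove both aryl acetates as methyl acetate, while the ortho-disubstituted benzoate of the long-chain alcohol (sterically shielded, conjugated, and hydrogen-bonded to the freed 2-OH) exchanges far more slowly, and the acidic medium protects the catechol from aerial oxidation.

**Compound list**

1 | 2,3-dihydroxybenzoic acid | O=C(O)c1cccc(O)c1O | starting material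
2 | 2,3-diacetoxybenzoic acid | CC(=O)Oc1cccc(C(=O)O)c1OC(C)=O | intermediate
3 | tert-butyl 3-hydroxypropanoate | CC(C)(C)OC(=O)CCO | starting material
4 | 2,3-diacetoxybenzoyl chloride | CC(=O)Oc1cccc(C(=O)Cl)c1OC(C)=O | intermediate (not isolated)
5 | tert-butyl 3-[(2,3-diacetoxybenzoyl)oxy]propanoate | CC(C)(C)OC(=O)CCOC(=O)c1cccc(OC(C)=O)c1OC(C)=O | intermediate
6 | 3-[(2,3-diacetoxybenzoyl)oxy]propanoic acid | O=C(O)CCOC(=O)c1cccc(OC(C)=O)c1OC(C)=O | intermediate
7 | tricosanoic acid | CCCCCCCCCCCCCCCCCCCCCCC(=O)O | starting material
8 | tetracosyl 2,3-diacetoxybenzoate | CCCCCCCCCCCCCCCCCCCCCCCCOC(=O)c1cccc(OC(C)=O)c1OC(C)=O | intermediate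
9 | Gentiside K (tetracosyl 2,3-dihydroxybenzoate) | CCCCCCCCCCCCCCCCCCCCCCCCOC(=O)c1cccc(O)c1O | target

Total step count: 5. Longest linear sequence: 5 steps (1 → 2 → 5 → 6 → 8 → 9); tricosanoic acid 7 enters as a purchased partner in step 4.

**Steps most likely to fail**

Step 4 (mixed Kolbe electrolysis). What may go wrong:
- preferential discharge of the more acidic carboxylate, so that homocoupling dominates;
- passivation of the electrodes by the waxy hydrocarbon;
- further oxidation of the β-acyloxyethyl radical with participation of the neighbouring carbonyl oxygen (Hofer–Moest pathway).

The fallback sets out from 2 and comes back to the route at 8. Acid 2 is converted into the acid chloride 4 exactly as in step 2. Compound 4 is then treated with purchased tetracosan-1-ol (CCCCCCCCCCCCCCCCCCCCCCCCO) and pyridine in CH2Cl2/toluene at 40 °C, which should give 8 directly by simple O-acylation. The chain is then bought complete instead of being assembled, and compounds 3, 5, 6 and 7 are no longer needed. No new compound is made on the way.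

Step 5 (deacetylation). What may go wrong:
- slow cleavage of the hindered 2-acetate, so that prolonged acid methanolysis begins to exchange the tetracosyl ester for a methyl ester.

The fallback sets out from 8 and comes back at 9. Alcoholysis is replaced by aminolysis in an alcohol-free medium: pyrrolidine (2.5 equiv), THF, 0 °C, under argon, then quench with dilute aqueous HCl. The activated aryl acetates should transfer their acyl groups irreversibly to the amine, while the alkyl benzoate reacts far more slowly. No alcohol or alkoxide is present that could displace the tetracosyl group. No new compound is made on the way.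

Step 2 (acylation of the β-hydroxy ester). What may go wrong:
- acetyl transfer from the aryl acetates to the primary alcohol under base;
- base-induced β-elimination of the aroyloxy group from the β-acyloxy ester during reaction or work-up.

The fallback sets out from 2 and comes back at 6, bypassing 5 and step 3. Acid 2 is neutralised with Cs2CO3 (0.5 equiv) in DMF to give caesium 2,3-diacetoxybenzoate F1, used in threefold excess over the lactone. F1 opens oxetan-2-one (β-propiolactone, O=C1CCO1) at rt by SN2 attack at the β-CH2 with alkyl–oxygen cleavage, the known carboxylate ring-opening of this lactone. This gives caesium 3-[(2,3-diacetoxybenzoyl)oxy]propanoate F2, which is acidified with dilute HCl to 6. The excess of F1 suppresses chain growth by further lactone opening, and surplus 2 is recovered. No alcohol nucleophile and no base-sensitive β-acyloxy ester occur in this sequence.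

**Further compounds**

F0 | step 4 | none | none
F0 | step 5 | none | none
F1 | step 2 | caesium 2,3-diacetoxybenzoate | CC(=O)Oc1cccc(C(=O)[O-])c1OC(C)=O.[Cs+]
F2 | step 2 | caesium 3-[(2,3-diacetoxybenzoyl)oxy]propanoate | CC(=O)Oc1cccc(C(=O)OCCC(=O)[O-])c1OC(C)=O.[Cs+]
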